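**Retrosynthetic overview**
- The strategy rests on ring B: C1' carries the carboxyl and sits between C2' (diaryl ether oxygen) and C6' (hydroxyl), with the C4' methyl para to it. This contiguous O–C(CO2H)–O triad is what an oxygen nucleophile followed by carbon dioxide writes onto a 3-alkoxybenzyne.
- Last disconnection: the ring-A methyl ester and both MOM ethers go back to a bis-MOM diacid; the two carboxyls are told apart by sterics (one ortho substituent on ring A, two on ring B).
- Key disconnection: the O–C2' and C1'–CO2H bonds are formed together from the ring-A phenoxide-carboxylate dianion, 3-(methoxymethoxy)-5-methylbenzyne and carbon dioxide.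
- Ring A acid comes from vanillin (silylation, Baeyer–Villiger, MOM, directed chlorination between the two oxygens, desilylation, ortho-formylation, oxidation). The aryne precursor comes from orcinol (mono-MOM, carbamate, directed silylation, triflation).
- No ring is formed in the route; both benzene rings come from the starting materials.

Key step: step 12

Remark: the target has no stereocentre and no configurationally stable axis, so it is achiral and the route needs no stereocontrol.

**Step 1**
Reactants: 1 vanillin
Product: 2 3-methoxy-4-(triisopropylsilyloxy)benzaldehyde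
Conditions: TIPSCl, imidazole, DMF, rt
Reagents that add atoms: triisopropylsilyl chloride, CC(C)[Si](Cl)(C(C)C)C(C)C
Why: Imidazole-promoted silylation masks the phenol that later becomes the ring-A phenoxide as a bulky ether that is inert to peracid and alkyllithium and does not direct metalation.

**Step 2**
Reactants: 2 3-methoxy-4-(triisopropylsilyloxy)benzaldehyde
Product: 4 3-methoxy-4-(triisopropylsilyloxy)phenol, via aryl formate 3 (not isolated)
Conditions: mCPBA, CH2Cl2, 0 °C → rt; then Et3N, MeOH, rt
Reagents that add atoms: meta-chloroperoxybenzoic acid, O=C(OO)c1cccc(Cl)c1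
Why: Baeyer–Villiger (Dakin-type) oxidation of the electron-rich benzaldehyde should proceed by aryl migration to the formate, which mild methanolysis cleaves without touching the aryl TIPS ether.

**Step 3**
Reactants: 4 3-methoxy-4-(triisopropylsilyloxy)phenol
Product: 5 triisopropyl[2-methoxy-4-(methoxymethoxy)phenoxy]silane
Conditions: MOMCl, i-Pr2NEt, CH2Cl2, 0 °C → rt
Reagents that add atoms: chloromethyl methyl ether, COCCl
Why: O-alkylation of the free phenol with MOMCl installs the acetal that protects the future C5 hydroxyl and directs the next metalation.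

**Step 4**
Reactants: 5 triisopropyl[2-methoxy-4-(methoxymethoxy)phenoxy]silane
Product: 7 [3-chloro-2-methoxy-4-(methoxymethoxy)phenoxy]triisopropylsilane, via aryllithium 6 (not isolated)
Conditions: n-BuLi, TMEDA, THF, −78 → 0 °C; then C2Cl6, −78 °C → rt
Reagents that add atoms: hexachloroethane, ClC(Cl)(Cl)C(Cl)(Cl)Cl
Why: Directed ortho-metalation should occur at the carbon flanked by the methoxy and MOM-oxy groups (cooperative 1,3-directing effect; the OTIPS group does not direct), and hexachloroethane chlorinates the aryllithium, placing chlorine at the future C4 of ring A.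

**Step 5**
Reactants: 7 [3-chloro-2-methoxy-4-(methoxymethoxy)phenoxy]triisopropylsilane
Product: 8 3-chloro-2-methoxy-4-(methoxymethoxy)phenol
Conditions: TBAF, THF, 0 °C; aq. NH4Cl
Reagents that add atoms: none
Why: Fluoride cleaves the aryl Si–O bond selectively, while the MOM ether and the aryl chloride are inert.

**Step 6**
Reactants: 8 3-chloro-2-methoxy-4-(methoxymethoxy)phenol
Product: 9 4-chloro-2-hydroxy-3-methoxy-5-(methoxymethoxy)benzaldehyde
Conditions: MgCl2, Et3N, (CH2O)n, MeCN, 80 °C; aq. citric acid work-up
Reagents that add atoms: paraformaldehyde (formaldehyde), C=O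
Why: Magnesium-mediated ortho-formylation of phenols (Casnati–Skattebøl) delivers formaldehyde within the magnesium phenoxide to the only free carbon next to the hydroxyl, and the basic medium leaves the MOM ether intact.

**Step 7**
Reactants: 9 4-chloro-2-hydroxy-3-methoxy-5-(methoxymethoxy)benzaldehyde
Product: 10 4-chloro-2-hydroxy-3-methoxy-5-(methoxymethoxy)benzoic acid
Conditions: NaClO2, NaH2PO4, 2-methyl-2-butene, t-BuOH/H2O, 0 °C → rt
Reagents that add atoms: sodium chlorite, [Na+].[O-]Cl=O
Why: Pinnick oxidation converts the aldehyde into the acid in a buffered medium that spares the MOM ether, the alkene removing hypochlorous acid before it can chlorinate the ring.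

**Step 8**
Reactants: 11 orcinol (anhydrous)
Product: 12 3-(methoxymethoxy)-5-methylphenol
Conditions: MOMCl (1.0 equiv), i-Pr2NEt, THF, 0 °C → rt; chromatography
Reagents that add atoms: chloromethyl methyl ether, COCCl
Why: Statistical mono-alkylation of the symmetrical diol with one equivalent of MOMCl should give the mono-ether, separable from diol and bis-ether, which are recycled.

**Step 9**
Reactants: 12 3-(methoxymethoxy)-5-methylphenol
Product: 13 3-(methoxymethoxy)-5-methylphenyl N-isopropylcarbamate
Conditions: i-PrNCO, Et3N (cat.), CH2Cl2, rt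
Reagents that add atoms: isopropyl isocyanate, CC(C)N=C=O
Why: Base-catalysed addition of the phenol to the isocyanate gives the N-isopropylcarbamate, a strong ortho-director that is later removable under mild base.

**Step 10**
Reactants: 13 3-(methoxymethoxy)-5-methylphenyl N-isopropylcarbamate
Product: 17 3-(methoxymethoxy)-5-methyl-2-(trimethylsilyl)phenyl N-isopropylcarbamate, via N-silyl carbamate 14 (not isolated), via aryllithium 15 (not isolated), via N-silyl C-silyl carbamate 16 (not isolated)
Conditions: TBSOTf, TMEDA, Et2O, 0 °C → rt; n-BuLi, TMEDA, −78 °C; TMSCl, −78 °C → rt; aq. NH4Cl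
Reagents that add atoms: trimethylsilyl chloride, C[Si](C)(C)Cl
Why: After in situ N-silylation (which prevents fragmentation of an N-lithio carbamate), directed ortho-metalation should occur at C2 between the carbamate and MOM-oxy groups, TMSCl traps the aryllithium, and work-up hydrolyses the N–Si bond.

**Step 11**
Reactants: 17 3-(methoxymethoxy)-5-methyl-2-(trimethylsilyl)phenyl N-isopropylcarbamate
Product: 19 3-(methoxymethoxy)-5-methyl-2-(trimethylsilyl)phenyl trifluoromethanesulfonate, via silyl phenol 18 (not isolated)
Conditions: DBU, Et2NH, MeCN, 40 °C; then PhNTf2, rt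
Reagents that add atoms: N-phenylbis(trifluoromethanesulfonimide), O=S(=O)(N(c1ccccc1)S(=O)(=O)C(F)(F)F)C(F)(F)F
Why: DBU deprotonates the N–H carbamate, which fragments (E1cB) to the phenoxide and isopropyl isocyanate (scavenged by diethylamine), and PhNTf2 triflates the phenoxide in the same flask.

**Step 12**
Reactants: 10 4-chloro-2-hydroxy-3-methoxy-5-(methoxymethoxy)benzoic acid (1.2 equiv); 19 3-(methoxymethoxy)-5-methyl-2-(trimethylsilyl)phenyl trifluoromethanesulfonate; 20 carbon dioxide
Product: 24 2-[6-carboxy-3-chloro-2-methoxy-4-(methoxymethoxy)phenoxy]-6-(methoxymethoxy)-4-methylbenzoic acid, via dipotassium salt 21 (not isolated), via aryne 22 (not isolated), via arylpotassium 23 (not isolated)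
Conditions: KH (2 equiv per 10), THF, 0 °C → rt; then dry 18-crown-6, KF, CO2 (1 atm), slow addition of 19, 0 °C → rt; cold dil. HCl to pH 3
Reagents that add atoms: none
Why: Proposed new method: fluoride removes the trimethylsilyl group of 19 and triflate leaves to give 3-alkoxybenzyne 22, whose triple bond is distorted by the inductively withdrawing MOM-oxy group so that the phenoxide oxygen of dianion 21 adds at the carbon remote from it (the future C2') and the charge arrives at C1', next to the MOM-oxy group, as arylpotassium 23. In dry THF with no proton donor left (deprotonation by KH releases only hydrogen) this anion should be carboxylated by dissolved carbon dioxide, which sets the C6'(O)–C1'(CO2H)–C2'(OAr) pattern of ring B in one operation. The closest known reactions are the aryne–amine–carbon dioxide three-component synthesis of anthranilic acids and the O-arylation of phenoxides by 3-alkoxybenzynes at the meta carbon; the union of a phenoxide, an aryne and carbon dioxide is not established. No ring is closed and no stereocentre is formed. The step needs regioselective addition (secured by the 3-alkoxy group of the aryne), attack through the phenoxide and not the carboxylate (secured by the higher nucleophilicity of the phenoxide oxygen) and capture of carbon dioxide ahead of protons (secured by the aprotic medium and the carbon dioxide atmosphere). Ring A enters as the carboxylate because an ester at that position would acylate the C1' anion and close a xanthone.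

**Step 13**
Reactants: 24 2-[6-carboxy-3-chloro-2-methoxy-4-(methoxymethoxy)phenoxy]-6-(methoxymethoxy)-4-methylbenzoic acid
Product: 26 2-[3-chloro-4-hydroxy-2-methoxy-6-(methoxycarbonyl)phenoxy]-6-hydroxy-4-methylbenzoic acid, via deprotected diacid 25 (not isolated)
Conditions: HCl (1.25 M in MeOH), rt, then 45 °C
Reagents that add atoms: methanol, CO
Why: Methanolic HCl cleaves both MOM acetals and should then effect Fischer esterification only at the ring-A carboxyl, which has one ortho substituent, while the 2,6-disubstituted ring-B carboxyl cannot reach the tetrahedral intermediate (Victor Meyer esterification rule).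

**Compound list**
1 | vanillin | COc1cc(C=O)ccc1O | starting material
2 | 3-methoxy-4-(triisopropylsilyloxy)benzaldehyde | COc1cc(C=O)ccc1O[Si](C(C)C)(C(C)C)C(C)C | intermediate
3 | 3-methoxy-4-(triisopropylsilyloxy)phenyl formate | COc1cc(OC=O)ccc1O[Si](C(C)C)(C(C)C)C(C)C | intermediate
4 | 3-methoxy-4-(triisopropylsilyloxy)phenol | COc1cc(O)ccc1O[Si](C(C)C)(C(C)C)C(C)C | intermediate
5 | triisopropyl[2-methoxy-4-(methoxymethoxy)phenoxy]silane | COCOc1ccc(O[Si](C(C)C)(C(C)C)C(C)C)c(OC)c1 | intermediate
6 | [2-methoxy-6-(methoxymethoxy)-3-(triisopropylsilyloxy)phenyl]lithium | COCOc1ccc(O[Si](C(C)C)(C(C)C)C(C)C)c(OC)c1[Li] | intermediate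
7 | [3-chloro-2-methoxy-4-(methoxymethoxy)phenoxy]triisopropylsilane | COCOc1ccc(O[Si](C(C)C)(C(C)C)C(C)C)c(OC)c1Cl | intermediate
8 | 3-chloro-2-methoxy-4-(methoxymethoxy)phenol | COCOc1ccc(O)c(OC)c1Cl | intermediate
9 | 4-chloro-2-hydroxy-3-methoxy-5-(methoxymethoxy)benzaldehyde | COCOc1cc(C=O)c(O)c(OC)c1Cl | intermediate
10 | 4-chloro-2-hydroxy-3-methoxy-5-(methoxymethoxy)benzoic acid | OC(=O)c1cc(OCOC)c(Cl)c(OC)c1O | intermediate
11 | orcinol (5-methylbenzene-1,3-diol) | Cc1cc(O)cc(O)c1 | starting material
12 | 3-(methoxymethoxy)-5-methylphenol | COCOc1cc(C)cc(O)c1 | intermediate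
13 | 3-(methoxymethoxy)-5-methylphenyl N-isopropylcarbamate | COCOc1cc(C)cc(OC(=O)NC(C)C)c1 | intermediate
14 | 3-(methoxymethoxy)-5-methylphenyl N-(tert-butyldimethylsilyl)-N-isopropylcarbamate | COCOc1cc(C)cc(OC(=O)N(C(C)C)[Si](C)(C)C(C)(C)C)c1 | intermediate
15 | 2-lithio derivative of 14 (lithium at the ring carbon between the carbamate and MOM-oxy groups) | COCOc1cc(C)cc(OC(=O)N(C(C)C)[Si](C)(C)C(C)(C)C)c1[Li] | intermediate
16 | 3-(methoxymethoxy)-5-methyl-2-(trimethylsilyl)phenyl N-(tert-butyldimethylsilyl)-N-isopropylcarbamate | COCOc1cc(C)cc(OC(=O)N(C(C)C)[Si](C)(C)C(C)(C)C)c1[Si](C)(C)C | intermediate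
17 | 3-(methoxymethoxy)-5-methyl-2-(trimethylsilyl)phenyl N-isopropylcarbamate | COCOc1cc(C)cc(OC(=O)NC(C)C)c1[Si](C)(C)C | intermediate
18 | 3-(methoxymethoxy)-5-methyl-2-(trimethylsilyl)phenol | COCOc1cc(C)cc(O)c1[Si](C)(C)C | intermediate
19 | 3-(methoxymethoxy)-5-methyl-2-(trimethylsilyl)phenyl trifluoromethanesulfonate | COCOc1cc(C)cc(OS(=O)(=O)C(F)(F)F)c1[Si](C)(C)C | intermediate
20 | carbon dioxide | O=C=O | starting material
21 | dipotassium 4-chloro-3-methoxy-5-(methoxymethoxy)-2-oxidobenzoate | [K+].[K+].[O-]C(=O)c1cc(OCOC)c(Cl)c(OC)c1[O-] | intermediate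
22 | 3-(methoxymethoxy)-5-methylbenzyne | COCOC1=CC(C)=CC#C1 | intermediate
23 | dipotassium salt of the C1' aryl anion of the diaryl ether (carboxylate on ring A, carbanion on ring B between the ether oxygen and the MOM-oxy group) | [K+].[K+].[O-]C(=O)c1cc(OCOC)c(Cl)c(OC)c1Oc1cc(C)cc(OCOC)[c-]1 | intermediate
24 | 2-[6-carboxy-3-chloro-2-methoxy-4-(methoxymethoxy)phenoxy]-6-(methoxymethoxy)-4-methylbenzoic acid | OC(=O)c1cc(OCOC)c(Cl)c(OC)c1Oc1cc(C)cc(OCOC)c1C(=O)O | intermediate
25 | 2-(6-carboxy-3-chloro-4-hydroxy-2-methoxyphenoxy)-6-hydroxy-4-methylbenzoic acid | OC(=O)c1cc(O)c(Cl)c(OC)c1Oc1cc(C)cc(O)c1C(=O)O | intermediate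
26 | 2-[3-chloro-4-hydroxy-2-methoxy-6-(methoxycarbonyl)phenoxy]-6-hydroxy-4-methylbenzoic acid | COC(=O)c1cc(O)c(Cl)c(OC)c1Oc1cc(C)cc(O)c1C(=O)O | target

**Totals**
Total step count: 13 (steps 1–7 for ring A, steps 8–11 for the aryne precursor, steps 12–13 for union and end game).
Longest linear sequence: 9 steps (vanillin → target through steps 1–7, 12 and 13).

**Steps most likely to fail**

1. Step 12 (proposed new method). Three processes could divert it: carbonation of the phenoxide oxygen before it meets the aryne (which would pass the aryl group on as an O-acyl product), proton capture by the C1' anion before carboxylation, and O-arylation through the carboxylate. The fallback uses known chemistry and sets out from 10, which is converted (MeI, KHCO3, DMF) into methyl 4-chloro-2-hydroxy-3-methoxy-5-(methoxymethoxy)benzoate F1. Separately, commercial 3-bromo-5-methylphenol is protected (MOMCl, i-Pr2NEt) as 1-bromo-3-(methoxymethoxy)-5-methylbenzene F2. This is deprotonated between bromine and the MOM-oxy group (LDA, THF, −78 °C) and quenched with carbon dioxide to give 2-bromo-6-(methoxymethoxy)-4-methylbenzoic acid F3. An ortho-carboxylate-assisted Ullmann ether coupling of F1 with F3 (CuI, Cs2CO3, pyridine–toluene, 110 °C) should give 2-[3-chloro-2-methoxy-6-(methoxycarbonyl)-4-(methoxymethoxy)phenoxy]-6-(methoxymethoxy)-4-methylbenzoic acid F4. Removal of both MOM groups (HCl in MeOH, rt, no heating) returns to the route at target 26.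

2. Step 13. The electron-rich 2,6-dioxygenated ring-B acid may lose carbon dioxide in warm acid, or the two carboxyls may be discriminated incompletely. The fallback sets out from 24, which is alkylated at both carboxylates (allyl bromide, K2CO3, DMF) to the diallyl ester of the bis-MOM diacid F5. Methoxide (NaOMe, MeOH, rt) should transesterify only the unhindered ring-A ester, giving the ring-A methyl ester ring-B allyl ester bis-MOM ether F6. Cold methanolic HCl (rt) removes the MOM groups to give allyl 2-[3-chloro-4-hydroxy-2-methoxy-6-(methoxycarbonyl)phenoxy]-6-hydroxy-4-methylbenzoate F7. Palladium-catalysed deallylation (Pd(PPh3)4, morpholine, THF, rt) frees the ring-B acid under neutral conditions and returns to the route at target 26.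

3. Step 6. The methoxy group next to the phenol may chelate magnesium and make formylation sluggish, and long heating with the magnesium salt may erode the MOM ether. The fallback sets out from 8, which is carbamoylated (NaH, ClCONEt2, THF) to 3-chloro-2-methoxy-4-(methoxymethoxy)phenyl N,N-diethylcarbamate F8. Carbamate-directed ortho-lithiation (s-BuLi, TMEDA, THF, −78 °C) and a carbon dioxide quench at that temperature should give 4-chloro-2-(diethylcarbamoyloxy)-3-methoxy-5-(methoxymethoxy)benzoic acid F9. Hydrolysis of the carbamate (KOH, EtOH/H2O, reflux; careful acidification) returns to the route at compound 10, bypassing 9.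

**Further compounds**
F1 | step 12 | methyl 4-chloro-2-hydroxy-3-methoxy-5-(methoxymethoxy)benzoate | COC(=O)c1cc(OCOC)c(Cl)c(OC)c1O
F2 | step 12 | 1-bromo-3-(methoxymethoxy)-5-methylbenzene | COCOc1cc(C)cc(Br)c1
F3 | step 12 | 2-bromo-6-(methoxymethoxy)-4-methylbenzoic acid | COCOc1cc(C)cc(Br)c1C(=O)O
F4 | step 12 | 2-[3-chloro-2-methoxy-6-(methoxycarbonyl)-4-(methoxymethoxy)phenoxy]-6-(methoxymethoxy)-4-methylbenzoic acid | COC(=O)c1cc(OCOC)c(Cl)c(OC)c1Oc1cc(C)cc(OCOC)c1C(=O)O
F5 | step 13 | allyl 2-[6-(allyloxycarbonyl)-3-chloro-2-methoxy-4-(methoxymethoxy)phenoxy]-6-(methoxymethoxy)-4-methylbenzoate | C=CCOC(=O)c1cc(OCOC)c(Cl)c(OC)c1Oc1cc(C)cc(OCOC)c1C(=O)OCC=C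
F6 | step 13 | allyl 2-[3-chloro-2-methoxy-6-(methoxycarbonyl)-4-(methoxymethoxy)phenoxy]-6-(methoxymethoxy)-4-methylbenzoate | COC(=O)c1cc(OCOC)c(Cl)c(OC)c1Oc1cc(C)cc(OCOC)c1C(=O)OCC=C
F7 | step 13 | allyl 2-[3-chloro-4-hydroxy-2-methoxy-6-(methoxycarbonyl)phenoxy]-6-hydroxy-4-methylbenzoate | COC(=O)c1cc(O)c(Cl)c(OC)c1Oc1cc(C)cc(O)c1C(=O)OCC=C
F8 | step 6 | 3-chloro-2-methoxy-4-(methoxymethoxy)phenyl N,N-diethylcarbamate | CCN(CC)C(=O)Oc1ccc(OCOC)c(Cl)c1OC
F9 | step 6 | 4-chloro-2-(diethylcarbamoyloxy)-3-methoxy-5-(methoxymethoxy)benzoic acid | CCN(CC)C(=O)Oc1c(C(=O)O)cc(OCOC)c(Cl)c1OC
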